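**Retrosynthetic overview**

1. Target 19 has a central ring C (aryloxy groups on C1, C2, C3; OH on C5). O–C2 carries ring D (4-chloro-3,5-dihydroxyphenyl); O–C1 and O–C3 carry two identical arms. Each arm is ring B (B1–O–ring A, B3-OH, B4–O–ring C, B5-OH, B6–ring G), with rings A and G both 2,4,6-trihydroxyphenyl.
2. The strategy rests on the B6–G1 bond of each arm: a tetra-ortho-substituted biaryl bond flanked by the hydroxyls on B5 and G2 (a 2,2'-biphenol) and by the B1 aryloxy group.
3. Last disconnections: all O–CH3 and O–CH2–O bonds (BBr3), then the two ring C (C1, C3)–O–B4 bonds by a twofold Ullmann coupling of arm phenol 12 with dibromide 17. Dibromide 17 (rings C and D) comes from C–H borylation of 2-chloro-1,3-dimethoxybenzene and Chan–Lam coupling with 2,6-dibromo-4-methoxyphenol.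
4. Key disconnection: B6–G1, by intramolecular anodic dehydrogenative coupling in 10, where an O–CH2–O bridge ties the B5 oxygen to a 3,5-dimethoxyphenoxy group (future ring G). Precursor 10 is made from 5-bromo-2-hydroxy-3-methoxybenzaldehyde by benzylation, Baeyer–Villiger oxidation, mixed-acetal formation and Ullmann etherification with 2,4,6-trimethoxyphenol.
5. Ring order: all benzene rings are bought. The only ring closed is the temporary seven-membered 1,3-dioxepine (step 6), opened again in the last step.

Key step: step 6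

Remark: the bridged biaryl axis in 11, 12 and 18 is a stereo element only while the O–CH2–O bridge is in place. These compounds are taken as racemates or mixtures of axial diastereomers, all of which converge on target 19, which has a symmetric ring G and no stereo element.

**Route**

Step 1
Reactants: 1 5-bromo-2-hydroxy-3-methoxybenzaldehyde
Product: 2 2-(benzyloxy)-5-bromo-3-methoxybenzaldehyde
Conditions: BnBr, K2CO3, DMF, 50 °C
Reagents that add atoms: benzyl bromide, BrCc1ccccc1
Why: Williamson ether synthesis on the single phenol, whose oxygen becomes the differentiated B4 oxygen.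

Step 2
Reactants: 2 2-(benzyloxy)-5-bromo-3-methoxybenzaldehyde
Product: 4 2-(benzyloxy)-5-bromo-3-methoxyphenol, via aryl formate 3 (not isolated)
Conditions: mCPBA, CH2Cl2, 0 °C → rt; then K2CO3 (cat.), MeOH, rt
Reagents that add atoms: mCPBA, OOC(=O)c1cccc(Cl)c1
Why: Baeyer–Villiger (Dakin-type) oxidation, in which the ortho-alkoxy aryl group migrates in preference to hydrogen, followed by methanolysis of the formate; it is run before any phloroglucinol-type ring is present.

Step 3
Reactants: 4 2-(benzyloxy)-5-bromo-3-methoxyphenol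
Product: 5 2-(benzyloxy)-5-bromo-3-methoxy-1-[(methylsulfanyl)methoxy]benzene
Conditions: NaH, ClCH2SMe, NaI (cat.), DMF, 0 °C → rt
Reagents that add atoms: chloromethyl methyl sulfide, CSCCl
Why: Williamson alkylation of the sodium phenoxide gives the methylthiomethyl ether, which carries the future acetal carbon.

Step 4
Reactants: 5 2-(benzyloxy)-5-bromo-3-methoxy-1-[(methylsulfanyl)methoxy]benzene; 6 3,5-dimethoxyphenol
Product: 8 2-(benzyloxy)-5-bromo-1-[(3,5-dimethoxyphenoxy)methoxy]-3-methoxybenzene, via chloromethyl ether 7 (not isolated)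
Conditions: SO2Cl2, CH2Cl2, −78 → 0 °C, evaporate; then 6, Cs2CO3, MeCN, 0 °C → rt
Reagents that add atoms: none
Why: Sulfuryl chloride turns the O,S-acetal into the aryl chloromethyl ether (Pummerer-type chlorosulfonium fragmentation), which O-alkylates the caesium phenoxide of 6 (Williamson-type acetal synthesis); the chloromethyl group is generated on the bromo-deactivated ring B so that the highly nucleophilic ring of 6 never carries it.

Step 5
Reactants: 8 2-(benzyloxy)-5-bromo-1-[(3,5-dimethoxyphenoxy)methoxy]-3-methoxybenzene; 9 2,4,6-trimethoxyphenol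
Product: 10 2-(benzyloxy)-1-[(3,5-dimethoxyphenoxy)methoxy]-3-methoxy-5-(2,4,6-trimethoxyphenoxy)benzene
Conditions: CuI (10 mol %), picolinic acid (20 mol %), K3PO4, DMSO, 90 °C, argon
Reagents that add atoms: none
Why: Ullmann-type copper-catalysed diaryl ether synthesis, pairing a bromide without ortho substituents with the di-ortho-methoxylated phenol, for which picolinic acid-ligated copper is suited; acetal and benzyl ether are inert to the base.

Step 6
Reactants: 10 2-(benzyloxy)-1-[(3,5-dimethoxyphenoxy)methoxy]-3-methoxy-5-(2,4,6-trimethoxyphenoxy)benzene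
Product: 11 4-(benzyloxy)-3,9,11-trimethoxy-1-(2,4,6-trimethoxyphenoxy)dibenzo[d,f][1,3]dioxepine (racemic axis)
Conditions: undivided cell, boron-doped diamond anode, Pt cathode, Bu4NBF4 (0.1 M), HFIP/CH2Cl2 (4:1), 0.005 M in 10, constant current 2 mA/cm2, 2.1 F/mol, 20 °C
Reagents that add atoms: none
Why: Proposed new method: anodic one-electron oxidation of the tetraoxygenated ring B gives an arene radical cation that is attacked at B6 by the ortho carbon of the tethered, phloroglucinol-type ring (future G1), and a second electron transfer with loss of two protons rearomatises both rings while H2 is evolved at the cathode. The closest known reaction type is the template-directed anodic ortho,ortho' coupling of boron- or silicon-bridged aryloxides, together with the hypervalent-iodine coupling of silicon-bridged aryl ethers; the formaldehyde acetal bridge has not been used in this way. The seven-membered 1,3-dioxepine closes by aryl–aryl bond formation between the two carbons ortho to the O–CH2–O bridge, a cyclisation in which both reacting carbons are arene ring atoms. No stereocenter arises; the bridged biaryl axis forms as a racemate and is no stereo element in the target. Regioselectivity is secured because the bridge oxygen on ring B has B6 as its only free ortho carbon (B4 is substituted) and the other ring is symmetric about its bridge oxygen, and ring A cannot cyclise because both of its ortho positions carry OMe. Intra- over intermolecular coupling and protection of the product from further oxidation rest on high dilution, HFIP as radical-cation-stabilising solvent and a charge limited to little more than 2 F/mol.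

Step 7
Reactants: 11 4-(benzyloxy)-3,9,11-trimethoxy-1-(2,4,6-trimethoxyphenoxy)dibenzo[d,f][1,3]dioxepine
Product: 12 3,9,11-trimethoxy-1-(2,4,6-trimethoxyphenoxy)dibenzo[d,f][1,3]dioxepin-4-ol (arm phenol, racemic axis)
Conditions: H2 (1 atm), Pd/C, EtOAc/MeOH, rt
Reagents that add atoms: none
Why: Catalytic hydrogenolysis cleaves only the aryl benzyl ether; methyl ethers, diaryl ethers and the diaryl formaldehyde acetal are stable to H2 over Pd/C.

Step 8
Reactants: 13 2-chloro-1,3-dimethoxybenzene
Product: 15 (4-chloro-3,5-dimethoxyphenyl)boronic acid, via pinacol boronate 14 (not isolated)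
Conditions: B2pin2 (0.6 equiv), [Ir(OMe)(cod)]2 (1.5 mol %), 4,4'-di-tert-butyl-2,2'-bipyridine (3 mol %), THF, 80 °C; then NaIO4, THF/H2O, 1 M HCl, rt
Reagents that add atoms: bis(pinacolato)diboron, CC1(C)OB(OC1(C)C)B1OC(C)(C)C(C)(C)O1; water, O
Why: Iridium-catalysed C–H borylation is sterically controlled and takes the only C–H bond without an ortho substituent (C5, para to Cl), and periodate cleavage of the pinacol frees the boronic acid.

Step 9
Reactants: 15 (4-chloro-3,5-dimethoxyphenyl)boronic acid; 16 2,6-dibromo-4-methoxyphenol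
Product: 17 1,3-dibromo-2-(4-chloro-3,5-dimethoxyphenoxy)-5-methoxybenzene
Conditions: Cu(OAc)2 (2 equiv), pyridine, Et3N, 4 Å MS, CH2Cl2, air, rt
Reagents that add atoms: none
Why: Chan–Lam coupling (oxidative copper-mediated O-arylation by an arylboronic acid) runs at room temperature, is established for 2,6-dihalophenols, and leaves the C–Br and C–Cl bonds untouched.

Step 10
Reactants: 12 3,9,11-trimethoxy-1-(2,4,6-trimethoxyphenoxy)dibenzo[d,f][1,3]dioxepin-4-ol (2.4 equiv); 17 1,3-dibromo-2-(4-chloro-3,5-dimethoxyphenoxy)-5-methoxybenzene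
Product: 18 1,3-bis{[3,9,11-trimethoxy-1-(2,4,6-trimethoxyphenoxy)dibenzo[d,f][1,3]dioxepin-4-yl]oxy}-2-(4-chloro-3,5-dimethoxyphenoxy)-5-methoxybenzene (fully protected target)
Conditions: CuI (0.4 equiv), picolinic acid (0.8 equiv), K3PO4, DMSO, 110 °C, argon
Reagents that add atoms: none
Why: Twofold Ullmann-type diaryl ether synthesis with the ligand class suited to couplings in which both partners are ortho-substituted; the flanked C–Cl bond of ring D is inert to copper and excess 12 drives the second substitution.

Step 11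
Reactants: 18 fully protected target
Product: 19 CNP0275555.0
Conditions: BBr3 (ca. 40 equiv), CH2Cl2, −78 °C → rt, argon; then ice-cold degassed aq. NaHSO3
Reagents that add atoms: none
Why: Lewis acid ether cleavage with BBr3 removes the fifteen methyl groups as MeBr and opens both diaryl formaldehyde acetals, while diaryl ether, biaryl and C–Cl bonds are inert, and the bisulfite quench captures the released formaldehyde before it can alkylate the phloroglucinol rings.

**Compound list**

1 | 5-bromo-2-hydroxy-3-methoxybenzaldehyde | COc1cc(Br)cc(C=O)c1O | starting material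
2 | 2-(benzyloxy)-5-bromo-3-methoxybenzaldehyde | COc1cc(Br)cc(C=O)c1OCc1ccccc1 | intermediate
3 | 2-(benzyloxy)-5-bromo-3-methoxyphenyl formate | COc1cc(Br)cc(OC=O)c1OCc1ccccc1 | intermediate (not isolated)
4 | 2-(benzyloxy)-5-bromo-3-methoxyphenol | COc1cc(Br)cc(O)c1OCc1ccccc1 | intermediate
5 | 2-(benzyloxy)-5-bromo-3-methoxy-1-[(methylsulfanyl)methoxy]benzene | COc1cc(Br)cc(OCSC)c1OCc1ccccc1 | intermediate
6 | 3,5-dimethoxyphenol | COc1cc(O)cc(OC)c1 | starting material
7 | 2-(benzyloxy)-5-bromo-1-(chloromethoxy)-3-methoxybenzene | COc1cc(Br)cc(OCCl)c1OCc1ccccc1 | intermediate (not isolated)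
8 | 2-(benzyloxy)-5-bromo-1-[(3,5-dimethoxyphenoxy)methoxy]-3-methoxybenzene | COc1cc(OC)cc(OCOc2cc(Br)cc(OC)c2OCc2ccccc2)c1 | intermediate
9 | 2,4,6-trimethoxyphenol | COc1cc(OC)c(O)c(OC)c1 | starting material
10 | 2-(benzyloxy)-1-[(3,5-dimethoxyphenoxy)methoxy]-3-methoxy-5-(2,4,6-trimethoxyphenoxy)benzene | COc1cc(OC)cc(OCOc2cc(Oc3c(OC)cc(OC)cc3OC)cc(OC)c2OCc2ccccc2)c1 | intermediate
11 | 4-(benzyloxy)-3,9,11-trimethoxy-1-(2,4,6-trimethoxyphenoxy)dibenzo[d,f][1,3]dioxepine (racemic axis) | COc1cc(OC)c2c(c1)OCOc1c(OCc3ccccc3)c(OC)cc(Oc3c(OC)cc(OC)cc3OC)c1-2 | intermediate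
12 | 3,9,11-trimethoxy-1-(2,4,6-trimethoxyphenoxy)dibenzo[d,f][1,3]dioxepin-4-ol (racemic axis) | COc1cc(OC)c2c(c1)OCOc1c(O)c(OC)cc(Oc3c(OC)cc(OC)cc3OC)c1-2 | intermediate
13 | 2-chloro-1,3-dimethoxybenzene | COc1cccc(OC)c1Cl | starting material
14 | 2-(4-chloro-3,5-dimethoxyphenyl)-4,4,5,5-tetramethyl-1,3,2-dioxaborolane | COc1cc(B2OC(C)(C)C(C)(C)O2)cc(OC)c1Cl | intermediate (not isolated)
15 | (4-chloro-3,5-dimethoxyphenyl)boronic acid | COc1cc(B(O)O)cc(OC)c1Cl | intermediate
16 | 2,6-dibromo-4-methoxyphenol | COc1cc(Br)c(O)c(Br)c1 | starting material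
17 | 1,3-dibromo-2-(4-chloro-3,5-dimethoxyphenoxy)-5-methoxybenzene | COc1cc(Br)c(Oc2cc(OC)c(Cl)c(OC)c2)c(Br)c1 | intermediate
18 | 1,3-bis{[3,9,11-trimethoxy-1-(2,4,6-trimethoxyphenoxy)dibenzo[d,f][1,3]dioxepin-4-yl]oxy}-2-(4-chloro-3,5-dimethoxyphenoxy)-5-methoxybenzene (mixture of axial diastereomers) | COc1cc(Oc2c(OC)cc(Oc3c(OC)cc(OC)cc3OC)c3-c4c(OC)cc(OC)cc4OCOc23)c(Oc2cc(OC)c(Cl)c(OC)c2)c(Oc2c(OC)cc(Oc3c(OC)cc(OC)cc3OC)c3-c4c(OC)cc(OC)cc4OCOc23)c1 | intermediate
19 | CNP0275555.0: 2-(4-chloro-3,5-dihydroxyphenoxy)-5-hydroxybenzene bearing on O–C1 and O–C3 a 2,6-dihydroxy-3-(2,4,6-trihydroxyphenyl)-4-(2,4,6-trihydroxyphenoxy)phenyl group each; no stereo element | Oc1cc(O)c(Oc2cc(O)c(Oc3cc(O)cc(Oc4c(O)cc(Oc5c(O)cc(O)cc5O)c(-c5c(O)cc(O)cc5O)c4O)c3Oc3cc(O)c(Cl)c(O)c3)c(O)c2-c2c(O)cc(O)cc2O)c(O)c1 | target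

**Step count**

Total: 11 steps (arm, steps 1–7; ring C/ring D fragment, steps 8–9; union and deprotection, steps 10–11). Longest linear sequence: 9 steps (1–7, 10, 11).

**Steps most likely to fail**

Step 6 (anodic ring closure). Three processes could defeat it: intermolecular C–C coupling through the free, highly nucleophilic positions of ring A; further oxidation of the product biaryl, which is more easily oxidised than 10; and anodic fragmentation at the acetal. The fallback makes the same B6–G1 bond across the same bridge by palladium-catalysed intramolecular direct arylation, a known reaction type. It sets out from 5 and returns at 11. Chloromethyl ether 7, generated from 5 as in step 4, is combined with purchased 2-bromo-3,5-dimethoxyphenol (COc1cc(O)c(Br)c(OC)c1) and Cs2CO3 in MeCN to give 2-(benzyloxy)-5-bromo-1-[(2-bromo-3,5-dimethoxyphenoxy)methoxy]-3-methoxybenzene F1. The unhindered ring B bromide of F1 is etherified with 9 under the conditions of step 5 to give 2-(benzyloxy)-1-[(2-bromo-3,5-dimethoxyphenoxy)methoxy]-3-methoxy-5-(2,4,6-trimethoxyphenoxy)benzene F2; the di-ortho-oxygenated bromide on the future ring G is expected to react much more slowly with copper. Pd(OAc)2, PCy3·HBF4, K2CO3 and pivalic acid in DMA at 120 °C should then insert into the remaining C–Br bond and close the dioxepine by concerted metalation–deprotonation at B6, the only C–H bond within reach, giving 11.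

Step 10 (twofold Ullmann coupling). The reaction may stall after the first C–O bond, with hydrodebromination of the second site, because the phenol carries two ortho substituents and each bromide sits next to the ring D aryloxy group. The fallback forms the two ring C–O–B4 bonds by nucleophilic aromatic substitution and attaches ring D last. It sets out from 12 and returns at 18. Phenol 12 (2.2 equiv), purchased 2,6-difluoro-4-methoxybenzaldehyde (COc1cc(F)c(C=O)c(F)c1) and Cs2CO3 in DMSO at 100–120 °C should displace both fluorides ortho to the formyl group and give 2,6-bis{[3,9,11-trimethoxy-1-(2,4,6-trimethoxyphenoxy)dibenzo[d,f][1,3]dioxepin-4-yl]oxy}-4-methoxybenzaldehyde F3. Baeyer–Villiger oxidation with mCPBA in CH2Cl2 gives the corresponding aryl formate F4, and methanolysis (K2CO3, MeOH) gives the 2,6-bis(aryloxy)-4-methoxyphenol F5. Chan–Lam coupling of F5 with boronic acid 15 (Cu(OAc)2, pyridine, Et3N, 4 Å MS, CH2Cl2, air) puts ring D on the central oxygen and gives 18.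

Step 11 (global deprotection). Cleavage may remain incomplete among nineteen C–O bonds; the bromomethyl ether and formaldehyde released from the two bridges may C-alkylate the freed phloroglucinol rings; and the polyphenol may oxidise in air during work-up. The fallback unmasks in two ordered stages, removing the bridge carbons while every phloroglucinol ring is still O-methylated. It sets out from 18 and returns at 19. Transthioacetalisation of 18 with BF3·OEt2 and 1,2-ethanedithiol in CH2Cl2 at 0 °C → rt hands both methylene carbons to sulfur as 1,3-dithiolane and should give the tetraphenol F6, with free OH on B5 and G2 of each arm and all fifteen methyl ethers intact. F6 is then demethylated with BBr3 in CH2Cl2 (−78 °C → rt), with degassed aqueous work-up, to give 19.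

**Further compounds**

F1 | step 6 | 2-(benzyloxy)-5-bromo-1-[(2-bromo-3,5-dimethoxyphenoxy)methoxy]-3-methoxybenzene | COc1cc(OC)c(Br)c(OCOc2cc(Br)cc(OC)c2OCc2ccccc2)c1
F2 | step 6 | 2-(benzyloxy)-1-[(2-bromo-3,5-dimethoxyphenoxy)methoxy]-3-methoxy-5-(2,4,6-trimethoxyphenoxy)benzene | COc1cc(OC)c(Br)c(OCOc2cc(Oc3c(OC)cc(OC)cc3OC)cc(OC)c2OCc2ccccc2)c1
F3 | step 10 | 2,6-bis{[3,9,11-trimethoxy-1-(2,4,6-trimethoxyphenoxy)dibenzo[d,f][1,3]dioxepin-4-yl]oxy}-4-methoxybenzaldehyde | COc1cc(Oc2c(OC)cc(Oc3c(OC)cc(OC)cc3OC)c3-c4c(OC)cc(OC)cc4OCOc23)c(C=O)c(Oc2c(OC)cc(Oc3c(OC)cc(OC)cc3OC)c3-c4c(OC)cc(OC)cc4OCOc23)c1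
F4 | step 10 | 2,6-bis{[3,9,11-trimethoxy-1-(2,4,6-trimethoxyphenoxy)dibenzo[d,f][1,3]dioxepin-4-yl]oxy}-4-methoxyphenyl formate | COc1cc(Oc2c(OC)cc(Oc3c(OC)cc(OC)cc3OC)c3-c4c(OC)cc(OC)cc4OCOc23)c(OC=O)c(Oc2c(OC)cc(Oc3c(OC)cc(OC)cc3OC)c3-c4c(OC)cc(OC)cc4OCOc23)c1
F5 | step 10 | 2,6-bis{[3,9,11-trimethoxy-1-(2,4,6-trimethoxyphenoxy)dibenzo[d,f][1,3]dioxepin-4-yl]oxy}-4-methoxyphenol | COc1cc(Oc2c(OC)cc(Oc3c(OC)cc(OC)cc3OC)c3-c4c(OC)cc(OC)cc4OCOc23)c(O)c(Oc2c(OC)cc(Oc3c(OC)cc(OC)cc3OC)c3-c4c(OC)cc(OC)cc4OCOc23)c1
F6 | step 11 | tetraphenol from 18 with both O–CH2–O bridges removed (OH on B5 and G2 of each arm, fifteen methyl ethers intact) | COc1cc(Oc2c(OC)cc(Oc3c(OC)cc(OC)cc3OC)c(-c3c(OC)cc(OC)cc3O)c2O)c(Oc2cc(OC)c(Cl)c(OC)c2)c(Oc2c(OC)cc(Oc3c(OC)cc(OC)cc3OC)c(-c3c(OC)cc(OC)cc3O)c2O)c1
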